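The 1,3-diketone chain is cut between its central CH and the ring-side carbonyl (aldol, then oxidation, from a ring carbaldehyde and protected dehydrozingerone); both phenols are masked as MOM ethers.
The ring is numbered C1 (CH with the acyl chain), C2 (CH-guaiacyl), C3 (CH2), C4=C5, C6 (CH-veratryl). C4=C5 is an unsubstituted cis ring alkene remote from the stereotriad C1/C2/C6, so the ring is opened there into an allyl group on C2 and a vinyl group on C6.
The open-chain diene is cut at C1–C6 (iridium/amine α-allylation of a 3-aryl-hex-5-enal) and at C1–C2 (iminium-catalysed malonate addition to protected coniferaldehyde).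
Forward: C1–C2 bond, adjustment of the two arms, C1–C6 bond, closure of the only new ring at C4=C5, side chain, deprotection.
Stereochemistry: C2 from the prolinol silyl ether of step 2, C6 from the iridium ligand and C1 from the amine of step 7; C1 is also the all-equatorial, thermodynamically preferred epimer, so leakage there can be corrected with base on the ring aldehyde.

Key step: step 8

Remark 1: the (S)-phosphoramidite–olefin ligand is assumed to give the (R)-configured benzylic carbon C6; if the sense is the reverse, its enantiomer is used, since the iridium catalyst alone sets C6.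
Remark 2: compounds 17 and 18 are 1,3-diketones, drawn as the hydrogen-bonded enol tautomer of the target SMILES; the tautomers interconvert.

Step 1
Reactants: 1 coniferaldehyde
Product: 2 (2E)-3-[3-methoxy-4-(methoxymethoxy)phenyl]prop-2-enal
Conditions: MOMCl, i-Pr2NEt, CH2Cl2, 0 °C to rt
Reagents that add atoms: chloromethyl methyl ether (MOMCl), COCCl
Why: O-alkylation of the phenol (MOM ether formation); the acetal should survive amine catalysis, ylide, hot LiCl/DMSO, hydride, the weakly acidic allylation, metathesis, enolate and periodinane, and leave under mild acid at the end.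

Step 2
Reactants: 2 (2E)-3-[3-methoxy-4-(methoxymethoxy)phenyl]prop-2-enal; 3 dimethyl malonate
Product: 4 dimethyl 2-{(1S)-1-[3-methoxy-4-(methoxymethoxy)phenyl]-3-oxopropyl}propanedioate
Conditions: (R)-2-{bis[3,5-bis(trifluoromethyl)phenyl](trimethylsilyloxy)methyl}pyrrolidine (10 mol%), EtOH, 0 °C
Reagents that add atoms: none
Why: Iminium-ion-catalysed Michael addition of a malonate to an enal: the (R)-diarylprolinol silyl ether forms the E-iminium ion and blocks one face of the β-carbon with its diaryl(silyloxy)methyl group, so the malonate should add to the open face and set the guaiacyl-bearing centre (later ring C2) as S.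

Step 3
Reactants: 4 dimethyl 2-{(1S)-1-[3-methoxy-4-(methoxymethoxy)phenyl]-3-oxopropyl}propanedioate
Product: 5 dimethyl 2-{(1S)-1-[3-methoxy-4-(methoxymethoxy)phenyl]but-3-en-1-yl}propanedioate
Conditions: Ph3PCH3Br (2.5 equiv), KN(SiMe3)2 (2.4 equiv), THF, −78 to 0 °C
Reagents that add atoms: methyltriphenylphosphonium bromide, C[P+](c1ccccc1)(c1ccccc1)c1ccccc1.[Br-]
Why: Wittig methylenation; one equivalent of ylide is spent on the acidic malonate C–H, whose anion is inert, and the second should convert the aldehyde into the terminal alkene at low temperature without touching the β-stereocentre.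

Step 4
Reactants: 5 dimethyl 2-{(1S)-1-[3-methoxy-4-(methoxymethoxy)phenyl]but-3-en-1-yl}propanedioate
Product: 6 methyl (3S)-3-[3-methoxy-4-(methoxymethoxy)phenyl]hex-5-enoate
Conditions: LiCl, H2O, DMSO, 150 °C
Reagents that add atoms: none
Why: Krapcho dealkoxycarbonylation (chloride attack on an ester methyl, loss of CO2, protonation) removes one ester under neutral conditions that should leave the MOM ether, the terminal alkene and the non-enolisable stereocentre untouched.

Step 5
Reactants: 6 methyl (3S)-3-[3-methoxy-4-(methoxymethoxy)phenyl]hex-5-enoate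
Product: 8 (3S)-3-[3-methoxy-4-(methoxymethoxy)phenyl]hex-5-enal, via aluminium hemiacetal 7 (not isolated)
Conditions: i-Bu2AlH (1.1 equiv), toluene, −78 °C; MeOH, then aq. potassium sodium tartrate
Reagents that add atoms: none
Why: Partial reduction of a methyl ester with DIBAL-H: hemiacetal 7 persists at −78 °C and collapses to the aldehyde only on aqueous work-up, so over-reduction should be limited.

Step 6
Reactants: 9 3,4-dimethoxybenzaldehyde
Product: 10 rac-1-(3,4-dimethoxyphenyl)prop-2-en-1-ol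
Conditions: CH2=CHMgBr, THF, 0 °C; aq. NH4Cl
Reagents that add atoms: vinylmagnesium bromide, C=C[Mg]Br
Why: Grignard 1,2-addition to the aldehyde; the racemic branched alcohol is used as such because the iridium catalyst of step 7 converts both enantiomers into the same allyl intermediate.

Step 7
Reactants: 8 (3S)-3-[3-methoxy-4-(methoxymethoxy)phenyl]hex-5-enal; 10 rac-1-(3,4-dimethoxyphenyl)prop-2-en-1-ol (1.5 equiv)
Product: 11 (2R,3S)-2-[(1R)-1-(3,4-dimethoxyphenyl)prop-2-en-1-yl]-3-[3-methoxy-4-(methoxymethoxy)phenyl]hex-5-enal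
Conditions: [Ir(cod)Cl]2 (3 mol%), (S)-5-(dinaphtho[2,1-d:1',2'-f][1,3,2]dioxaphosphepin-4-yl)-5H-dibenzo[b,f]azepine (12 mol%), (S)-2-{bis[3,5-bis(trifluoromethyl)phenyl](trimethylsilyloxy)methyl}pyrrolidine (15 mol%), (MeO)2P(O)OH (promoter), ClCH2CH2Cl, 25 °C
Reagents that add atoms: none
Why: Dual iridium/enamine catalysis (stereodivergent α-allylation of linear aldehydes with aryl vinyl carbinols): acid-promoted ionisation of 10 at the iridium phosphoramidite–olefin complex gives an allyliridium electrophile that is attacked at its aryl-bearing terminus on the face set by the ligand (C6, R), while the enamine of 8 with the (S)-prolinol silyl ether reacts on the face away from its bulky group (C1, R), each catalyst acting independently of the other and of the existing C2 centre.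

Step 8
Reactants: 11 (2R,3S)-2-[(1R)-1-(3,4-dimethoxyphenyl)prop-2-en-1-yl]-3-[3-methoxy-4-(methoxymethoxy)phenyl]hex-5-enal
Product: 12 (1R,2R,6S)-2-(3,4-dimethoxyphenyl)-6-[3-methoxy-4-(methoxymethoxy)phenyl]cyclohex-3-ene-1-carbaldehyde
Conditions: second-generation Grubbs catalyst (H2IMes)(PCy3)Cl2Ru=CHPh (5 mol%), CH2Cl2 (0.01 M), 40 °C
Reagents that add atoms: none
Why: Ring-closing olefin metathesis: the ruthenium benzylidene first exchanges onto the unhindered allyl terminus on C2, the resulting alkylidene adds [2+2] to the vinyl group on C6 and the metallacyclobutane cycloreverts, which forms C4=C5 and releases ethylene. The closest known reaction type is the metathesis closure of 1,7-dienes to cyclohexenes, which is established for α-(1-arylallyl) aldehydes that carry a second terminal alkene in the chain. The six-membered ring closes by joining the two terminal alkene carbons of one chain, and the ring size allows only the cis alkene. No stereocentre is formed or touched: C2 comes from step 2 and C1 and C6 from step 7, and all three substituents can sit equatorial on the half-chair that forms. The step needs cyclisation to outrun cross-metathesis oligomerisation and allyl-to-propenyl isomerisation, and the branching at every carbon between the two alkenes (C2, C1, C6) together with dilution should secure this. The free aldehyde, the MOM ether and the electron-rich arenes are tolerated by the catalyst.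

Step 9
Reactants: 13 dehydrozingerone
Product: 14 (3E)-4-[3-methoxy-4-(methoxymethoxy)phenyl]but-3-en-2-one
Conditions: MOMCl, i-Pr2NEt, CH2Cl2, 0 °C to rt
Reagents that add atoms: chloromethyl methyl ether (MOMCl), COCCl
Why: O-alkylation of the phenol (MOM ether formation), which removes the acidic phenol before enolate formation and lets one acid treatment free both phenols at the end.

Step 10
Reactants: 12 (1R,2R,6S)-2-(3,4-dimethoxyphenyl)-6-[3-methoxy-4-(methoxymethoxy)phenyl]cyclohex-3-ene-1-carbaldehyde; 14 (3E)-4-[3-methoxy-4-(methoxymethoxy)phenyl]but-3-en-2-one (1.3 equiv)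
Product: 16 (1E)-5-hydroxy-5-[(1R,2R,6S)-2-(3,4-dimethoxyphenyl)-6-[3-methoxy-4-(methoxymethoxy)phenyl]cyclohex-3-en-1-yl]-1-[3-methoxy-4-(methoxymethoxy)phenyl]pent-1-en-3-one (both carbinol epimers), via lithium enolate 15 (not isolated)
Conditions: LiN(i-Pr)2, THF, −78 °C; then 12, −78 °C; aq. NH4Cl
Reagents that add atoms: none
Why: Directed aldol addition: kinetic deprotonation of the methyl group of 14 (the styryl side has no γ-hydrogen) gives cross-conjugated enolate 15, which should add to the aldehyde at −78 °C faster than it deprotonates it; the new carbinol centre is unselective and is removed in step 11.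

Step 11
Reactants: 16 (1E)-5-hydroxy-5-[(1R,2R,6S)-2-(3,4-dimethoxyphenyl)-6-[3-methoxy-4-(methoxymethoxy)phenyl]cyclohex-3-en-1-yl]-1-[3-methoxy-4-(methoxymethoxy)phenyl]pent-1-en-3-one
Product: 17 (2Z,4E)-1-[(1R,2R,6S)-2-(3,4-dimethoxyphenyl)-6-[3-methoxy-4-(methoxymethoxy)phenyl]cyclohex-3-en-1-yl]-3-hydroxy-5-[3-methoxy-4-(methoxymethoxy)phenyl]penta-2,4-dien-1-one
Conditions: Dess–Martin periodinane (1.3 equiv), CH2Cl2, 0 °C to rt
Reagents that add atoms: none
Why: Dess–Martin oxidation of a β-hydroxy ketone to the 1,3-diketone, which rests as the conjugated enol; the alkenes and MOM ethers are inert to the periodinane, and C1, now α to a carbonyl, stays in its all-equatorial configuration.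

Step 12
Reactants: 17 (2Z,4E)-1-[(1R,2R,6S)-2-(3,4-dimethoxyphenyl)-6-[3-methoxy-4-(methoxymethoxy)phenyl]cyclohex-3-en-1-yl]-3-hydroxy-5-[3-methoxy-4-(methoxymethoxy)phenyl]penta-2,4-dien-1-one
Product: 18 (2Z,4E)-1-[(1R,2R,6S)-2-(3,4-dimethoxyphenyl)-6-(4-hydroxy-3-methoxyphenyl)cyclohex-3-en-1-yl]-3-hydroxy-5-(4-hydroxy-3-methoxyphenyl)penta-2,4-dien-1-one (CNP0290899.1)
Conditions: HCl (1 M) in MeOH/THF, 40 °C
Reagents that add atoms: none
Why: Acid-catalysed transacetalisation of both aryl MOM ethers to methanol; the enolised diketone, the ring alkene and the aryl methyl ethers should be stable to dilute methanolic HCl.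

Compound list
1 | coniferaldehyde, (2E)-3-(4-hydroxy-3-methoxyphenyl)prop-2-enal | COc1cc(/C=C/C=O)ccc1O | starting material
2 | (2E)-3-[3-methoxy-4-(methoxymethoxy)phenyl]prop-2-enal | COCOc1ccc(/C=C/C=O)cc1OC | intermediate
3 | dimethyl malonate | COC(=O)CC(=O)OC | starting material
4 | dimethyl 2-{(1S)-1-[3-methoxy-4-(methoxymethoxy)phenyl]-3-oxopropyl}propanedioate | COC(=O)C(C(=O)OC)[C@@H](c1ccc(OCOC)c(OC)c1)CC=O | intermediate
5 | dimethyl 2-{(1S)-1-[3-methoxy-4-(methoxymethoxy)phenyl]but-3-en-1-yl}propanedioate | COC(=O)C(C(=O)OC)[C@@H](c1ccc(OCOC)c(OC)c1)CC=C | intermediate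
6 | methyl (3S)-3-[3-methoxy-4-(methoxymethoxy)phenyl]hex-5-enoate | COC(=O)C[C@@H](c1ccc(OCOC)c(OC)c1)CC=C | intermediate
7 | diisobutylaluminium alkoxide of the methyl hemiacetal of 8 (both hemiacetal epimers) | COC(O[Al](CC(C)C)CC(C)C)C[C@@H](c1ccc(OCOC)c(OC)c1)CC=C | intermediate (not isolated)
8 | (3S)-3-[3-methoxy-4-(methoxymethoxy)phenyl]hex-5-enal | O=CC[C@@H](c1ccc(OCOC)c(OC)c1)CC=C | intermediate
9 | 3,4-dimethoxybenzaldehyde (veratraldehyde) | COc1ccc(C=O)cc1OC | starting material
10 | rac-1-(3,4-dimethoxyphenyl)prop-2-en-1-ol | C=CC(O)c1ccc(OC)c(OC)c1 | intermediate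
11 | (2R,3S)-2-[(1R)-1-(3,4-dimethoxyphenyl)prop-2-en-1-yl]-3-[3-methoxy-4-(methoxymethoxy)phenyl]hex-5-enal | O=C[C@H]([C@@H](c1ccc(OCOC)c(OC)c1)CC=C)[C@H](c1ccc(OC)c(OC)c1)C=C | intermediate (key-step precursor)
12 | (1R,2R,6S)-2-(3,4-dimethoxyphenyl)-6-[3-methoxy-4-(methoxymethoxy)phenyl]cyclohex-3-ene-1-carbaldehyde | O=C[C@@H]1[C@@H](c2ccc(OCOC)c(OC)c2)CC=C[C@H]1c1ccc(OC)c(OC)c1 | intermediate (key-step product)
13 | dehydrozingerone, (3E)-4-(4-hydroxy-3-methoxyphenyl)but-3-en-2-one | CC(=O)/C=C/c1ccc(O)c(OC)c1 | starting material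
14 | (3E)-4-[3-methoxy-4-(methoxymethoxy)phenyl]but-3-en-2-one | CC(=O)/C=C/c1ccc(OCOC)c(OC)c1 | intermediate
15 | lithium (3E)-4-[3-methoxy-4-(methoxymethoxy)phenyl]buta-1,3-dien-2-olate | [Li+].[O-]C(=C)/C=C/c1ccc(OCOC)c(OC)c1 | intermediate (not isolated)
16 | (1E)-5-hydroxy-5-[(1R,2R,6S)-2-(3,4-dimethoxyphenyl)-6-[3-methoxy-4-(methoxymethoxy)phenyl]cyclohex-3-en-1-yl]-1-[3-methoxy-4-(methoxymethoxy)phenyl]pent-1-en-3-one, both C5 epimers | COCOc1ccc(/C=C/C(=O)CC(O)[C@@H]2[C@@H](c3ccc(OCOC)c(OC)c3)CC=C[C@H]2c2ccc(OC)c(OC)c2)cc1OC | intermediate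
17 | (2Z,4E)-1-[(1R,2R,6S)-2-(3,4-dimethoxyphenyl)-6-[3-methoxy-4-(methoxymethoxy)phenyl]cyclohex-3-en-1-yl]-3-hydroxy-5-[3-methoxy-4-(methoxymethoxy)phenyl]penta-2,4-dien-1-one | COc1cc(/C=C/C(O)=C/C(=O)[C@@H]2[C@@H](c3ccc(OCOC)c(OC)c3)CC=C[C@H]2c2ccc(OC)c(OC)c2)ccc1OCOC | intermediate
18 | (2Z,4E)-1-[(1R,2R,6S)-2-(3,4-dimethoxyphenyl)-6-(4-hydroxy-3-methoxyphenyl)cyclohex-3-en-1-yl]-3-hydroxy-5-(4-hydroxy-3-methoxyphenyl)penta-2,4-dien-1-one | COc1cc(/C=C/C(O)=C/C(=O)[C@@H]2[C@@H](c3ccc(O)c(OC)c3)CC=C[C@H]2c2ccc(OC)c(OC)c2)ccc1O | target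

Total step count: 12. Longest linear sequence: 10 steps (1, 2, 3, 4, 5, 7, 8, 10, 11, 12); steps 6 and 9 prepare the two side fragments.

Steps most likely to fail

Step 7. The β-branched aldehyde may form its enamine slowly, and the electron-rich allylic alcohol may ionise outside the iridium cycle; both would erode facial control at the benzylic carbon and divert attack to the unsubstituted allyl terminus. The fallback sets out from 6 and comes back at 12, replacing the intermolecular allylation by an Ireland–Claisen rearrangement with 1,3-chirality transfer.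
- Ester 6 is saponified (LiOH, THF/H2O) to (3S)-3-[3-methoxy-4-(methoxymethoxy)phenyl]hex-5-enoic acid F1.
- Commercial (3E)-4-(3,4-dimethoxyphenyl)but-3-en-2-one is reduced with BH3·SMe2 and the (R)-methyl-CBS oxazaborolidine to (2S,3E)-4-(3,4-dimethoxyphenyl)but-3-en-2-ol F2.
- Steglich esterification (DCC, DMAP) joins the two to (2S,3E)-4-(3,4-dimethoxyphenyl)but-3-en-2-yl (3S)-3-[3-methoxy-4-(methoxymethoxy)phenyl]hex-5-enoate F3.
- Enolisation with LiN(i-Pr)2 and Me3SiCl in THF at −78 °C and warming should give, through the chair transition state with the carbinol methyl equatorial, (2R,3S)-2-[(1R,2E)-1-(3,4-dimethoxyphenyl)but-2-en-1-yl]-3-[3-methoxy-4-(methoxymethoxy)phenyl]hex-5-enoic acid F4. The carbinol configuration is transferred to C6 and the E-ketene acetal sets C1.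
- LiAlH4 reduces F4 to (2R,3S)-2-[(1R,2E)-1-(3,4-dimethoxyphenyl)but-2-en-1-yl]-3-[3-methoxy-4-(methoxymethoxy)phenyl]hex-5-en-1-ol F5, and Dess–Martin oxidation gives (2R,3S)-2-[(1R,2E)-1-(3,4-dimethoxyphenyl)but-2-en-1-yl]-3-[3-methoxy-4-(methoxymethoxy)phenyl]hex-5-enal F6.
- The same ring-closing metathesis, now releasing propene, returns to 12; any C1 epimer is equilibrated with DBU.

Step 3. The basic ylide deprotonates the malonate C–H and may also enolise the aldehyde, which opens the way to retro-Michael fragmentation, incomplete methylenation or loss of enantiomeric purity; the partial ester reduction of step 5 may in addition run on to the alcohol. The fallback sets out from 2 and 3 and comes back at 8. It exchanges the roles of the two arms, so the other catalyst enantiomer is used.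
- The Michael addition with the (S)-configured prolinol silyl ether gives dimethyl 2-{(1R)-1-[3-methoxy-4-(methoxymethoxy)phenyl]-3-oxopropyl}propanedioate F7.
- NaBH4 reduction and acid-catalysed lactonisation give methyl (3R,4R)-4-[3-methoxy-4-(methoxymethoxy)phenyl]-2-oxooxane-3-carboxylate F8.
- Krapcho conditions (LiCl, wet DMSO) give (4R)-4-[3-methoxy-4-(methoxymethoxy)phenyl]oxan-2-one F9.
- i-Bu2AlH at −78 °C gives the lactol (4R)-4-[3-methoxy-4-(methoxymethoxy)phenyl]oxan-2-ol F10.
- Wittig methylenation of the lactol, with no acidic malonate present, gives (3S)-3-[3-methoxy-4-(methoxymethoxy)phenyl]hex-5-en-1-ol F11, and Dess–Martin oxidation returns to 8.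

Step 10. Proton transfer from the hindered α-branched aldehyde to the enolate, retro-aldol cleavage on warming or dehydration of the aldol may compete, and the following oxidation may run on at the central carbon of the diketone. The fallback sets out from 12 and comes back at 17 by C-acylation instead of aldol and oxidation.
- Pinnick oxidation (NaClO2, NaH2PO4, 2-methylbut-2-ene, t-BuOH/H2O) gives (1R,2R,6S)-2-(3,4-dimethoxyphenyl)-6-[3-methoxy-4-(methoxymethoxy)phenyl]cyclohex-3-ene-1-carboxylic acid F12.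
- Carbonyldiimidazole converts it into [(1R,2R,6S)-2-(3,4-dimethoxyphenyl)-6-[3-methoxy-4-(methoxymethoxy)phenyl]cyclohex-3-en-1-yl](1H-imidazol-1-yl)methanone F13.
- Two equivalents of enolate 15 in THF at −78 °C acylate at carbon and give 17 directly.

Further compounds
F1 | step 7 | (3S)-3-[3-methoxy-4-(methoxymethoxy)phenyl]hex-5-enoic acid | OC(=O)C[C@@H](c1ccc(OCOC)c(OC)c1)CC=C
F2 | step 7 | (2S,3E)-4-(3,4-dimethoxyphenyl)but-3-en-2-ol | C[C@H](O)/C=C/c1ccc(OC)c(OC)c1
F3 | step 7 | (2S,3E)-4-(3,4-dimethoxyphenyl)but-3-en-2-yl (3S)-3-[3-methoxy-4-(methoxymethoxy)phenyl]hex-5-enoate | C[C@H](OC(=O)C[C@@H](c1ccc(OCOC)c(OC)c1)CC=C)/C=C/c1ccc(OC)c(OC)c1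
F4 | step 7 | (2R,3S)-2-[(1R,2E)-1-(3,4-dimethoxyphenyl)but-2-en-1-yl]-3-[3-methoxy-4-(methoxymethoxy)phenyl]hex-5-enoic acid | OC(=O)[C@H]([C@@H](c1ccc(OCOC)c(OC)c1)CC=C)[C@H](c1ccc(OC)c(OC)c1)/C=C/C
F5 | step 7 | (2R,3S)-2-[(1R,2E)-1-(3,4-dimethoxyphenyl)but-2-en-1-yl]-3-[3-methoxy-4-(methoxymethoxy)phenyl]hex-5-en-1-ol | OC[C@H]([C@@H](c1ccc(OCOC)c(OC)c1)CC=C)[C@H](c1ccc(OC)c(OC)c1)/C=C/C
F6 | step 7 | (2R,3S)-2-[(1R,2E)-1-(3,4-dimethoxyphenyl)but-2-en-1-yl]-3-[3-methoxy-4-(methoxymethoxy)phenyl]hex-5-enal | O=C[C@H]([C@@H](c1ccc(OCOC)c(OC)c1)CC=C)[C@H](c1ccc(OC)c(OC)c1)/C=C/C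
F7 | step 3 | dimethyl 2-{(1R)-1-[3-methoxy-4-(methoxymethoxy)phenyl]-3-oxopropyl}propanedioate | COC(=O)C(C(=O)OC)[C@H](c1ccc(OCOC)c(OC)c1)CC=O
F8 | step 3 | methyl (3R,4R)-4-[3-methoxy-4-(methoxymethoxy)phenyl]-2-oxooxane-3-carboxylate (trans; C3 epimerisable) | COC(=O)[C@@H]1C(=O)OCC[C@H]1c1ccc(OCOC)c(OC)c1
F9 | step 3 | (4R)-4-[3-methoxy-4-(methoxymethoxy)phenyl]oxan-2-one | O=C1C[C@H](c2ccc(OCOC)c(OC)c2)CCO1
F10 | step 3 | (4R)-4-[3-methoxy-4-(methoxymethoxy)phenyl]oxan-2-ol (both anomers) | OC1C[C@H](c2ccc(OCOC)c(OC)c2)CCO1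
F11 | step 3 | (3S)-3-[3-methoxy-4-(methoxymethoxy)phenyl]hex-5-en-1-ol | OCC[C@@H](c1ccc(OCOC)c(OC)c1)CC=C
F12 | step 10 | (1R,2R,6S)-2-(3,4-dimethoxyphenyl)-6-[3-methoxy-4-(methoxymethoxy)phenyl]cyclohex-3-ene-1-carboxylic acid | OC(=O)[C@@H]1[C@@H](c2ccc(OCOC)c(OC)c2)CC=C[C@H]1c1ccc(OC)c(OC)c1
F13 | step 10 | [(1R,2R,6S)-2-(3,4-dimethoxyphenyl)-6-[3-methoxy-4-(methoxymethoxy)phenyl]cyclohex-3-en-1-yl](1H-imidazol-1-yl)methanone | O=C(n1ccnc1)[C@@H]1[C@@H](c2ccc(OCOC)c(OC)c2)CC=C[C@H]1c1ccc(OC)c(OC)c1
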